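The phloroglucinol ring is not attached to the terpene but grown on C1' (the benzylic CH on quaternary C4 of ring A). A siloxyalkyne on C1' and 3-ethoxycyclobutenone are heated; the cyclobutenone opens to an ethoxyvinylketene, which adds to the alkyne and rearranges to the benzene ring in one operation. The step exploits the fact that the arene is 1,3,5-trioxygenated with its ipso carbon (bonded to C1') flanked by two C–O carbons and two ring CH positions left free for the formyl groups. The precursor is a guai-5-ene (five-membered ring A, seven-membered ring B) carrying C1'–C≡C–OSi(i-Pr)3 and a silyl-protected C11 carbinol, made from (R)-carvone by ring expansion, cyclopentene annulation and Ireland–Claisen rearrangement.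

Key step: step 18

Numbering: terpene atoms carry guaiane numbers. Ring A = C1–C2–C3–C4–C5 (five-membered); ring B = C1–C5–C6–C7–C8–C9–C10 (seven-membered); C11 = carbinol carbon on C7; C14 = methyl on C10; C15 = methyl on C4; C1' = benzylic CH on C4.

Remark: the ketene partner is kept as the ethyl vinylogous ester, so the arene oxygen para to C1' leaves the key step as an ethyl ether and is freed at the end by thiolate dealkylation; every other protecting group is a silyl group removed by fluoride.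

Step 1
Reactants: 1 (R)-(−)-carvone
Product: 2 (5R)-5-(2-hydroxypropan-2-yl)-2-methylcyclohex-2-en-1-one
Conditions: 50% aq. H2SO4, 0 °C → rt
Reagents that add atoms: water, O
Why: Acid-catalysed Markovnikov hydration of the isopropenyl group through its tertiary cation should install the C11 hydroxyl while the conjugated ring alkene and the existing stereocentre (future C7) stay untouched.

Step 2
Reactants: 2 (5R)-5-(2-hydroxypropan-2-yl)-2-methylcyclohex-2-en-1-one
Product: 3 (5R)-2-methyl-5-[2-(triethylsilyloxy)propan-2-yl]cyclohex-2-en-1-one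
Conditions: Et3SiOTf, 2,6-lutidine, CH2Cl2, −78 → 0 °C
Reagents that add atoms: triethylsilyl triflate, CC[Si](CC)(CC)OS(=O)(=O)C(F)(F)F
Why: Silylation of a tertiary alcohol with a silyl triflate and a hindered pyridine base is fast at low temperature and masks the carbinol as an ether that resists elimination in the ketone chemistry ahead.

Step 3
Reactants: 3 (5R)-2-methyl-5-[2-(triethylsilyloxy)propan-2-yl]cyclohex-2-en-1-one
Product: 4 (2R,5R)-2-methyl-5-[2-(triethylsilyloxy)propan-2-yl]cyclohexan-1-one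
Conditions: LiBH(s-Bu)3, THF, −78 °C; aq. NH4Cl; then NaOMe (cat.), MeOH, rt
Reagents that add atoms: none
Why: Conjugate hydride reduction of the β-unsubstituted enone by the bulky trialkylborohydride, followed by base equilibration of the new α-methyl centre, should favour the diequatorial trans-2,5-disubstituted cyclohexanone, so the future C10 methyl ends up trans to the C7 side chain.

Step 4
Reactants: 4 (2R,5R)-2-methyl-5-[2-(triethylsilyloxy)propan-2-yl]cyclohexan-1-one
Product: 5 (3R,6R)-6-methyl-3-[2-(triethylsilyloxy)propan-2-yl]-1-(trimethylsilyloxy)cyclohex-1-ene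
Conditions: LiN(i-Pr)2, THF, −78 °C; Me3SiCl; Et3N
Reagents that add atoms: chlorotrimethylsilane, C[Si](C)(C)Cl
Why: Kinetic deprotonation with the hindered amide base removes a proton from the less substituted α-CH2 (future C6), and O-silylation traps this enolate regioisomer as its silyl enol ether.

Step 5
Reactants: 5 (3R,6R)-6-methyl-3-[2-(triethylsilyloxy)propan-2-yl]-1-(trimethylsilyloxy)cyclohex-1-ene
Product: 6 2-methyl-5-[2-(triethylsilyloxy)propan-2-yl]-1-(trimethylsilyloxy)bicyclo[4.1.0]heptane (C2 and C5 as in 5; cis-fused cyclopropane as a mixture of face isomers)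
Conditions: Et2Zn, CH2I2, CH2Cl2, 0 °C → rt
Reagents that add atoms: diiodomethane, ICI
Why: Furukawa-type Simmons–Smith cyclopropanation of the electron-rich silyl enol ether delivers the methylene that becomes C5, and the face of attack is irrelevant because both new centres are lost in the next step.

Step 6
Reactants: 6 2-methyl-5-[2-(triethylsilyloxy)propan-2-yl]-1-(trimethylsilyloxy)bicyclo[4.1.0]heptane
Product: 8 (4R,7R)-7-methyl-4-[2-(triethylsilyloxy)propan-2-yl]cyclohept-2-en-1-one, via β-chloro ketone 7 (not isolated)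
Conditions: FeCl3, pyridine, DMF, 0 °C → rt; then NaOAc, MeOH, 50 °C
Reagents that add atoms: none
Why: Ito–Saegusa ring expansion, in which one-electron oxidation of the siloxycyclopropane by FeCl3 cleaves the internal cyclopropane bond to a ring-expanded β-keto radical that is chlorinated, and mild base then eliminates HCl to the cycloheptenone while pyridine buffers the tertiary silyl ether.

Step 7
Reactants: 8 (4R,7R)-7-methyl-4-[2-(triethylsilyloxy)propan-2-yl]cyclohept-2-en-1-one
Product: 9 (4R,7R)-1-(but-3-en-1-yl)-7-methyl-4-[2-(triethylsilyloxy)propan-2-yl]cyclohept-2-en-1-ol (both C1 epimers)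
Conditions: CH2=CHCH2CH2MgBr, CeCl3, THF, −78 → 0 °C; aq. NH4Cl
Reagents that add atoms: but-3-enylmagnesium bromide, C=CCC[Mg]Br
Why: Cerium-mediated Grignard 1,2-addition to the enone carbonyl suppresses enolisation at the methyl-bearing α-carbon and gives the tertiary allylic alcohol, whose carbinol configuration is immaterial.

Step 8
Reactants: 9 (4R,7R)-1-(but-3-en-1-yl)-7-methyl-4-[2-(triethylsilyloxy)propan-2-yl]cyclohept-2-en-1-ol
Product: 10 (4R,7S)-3-(but-3-en-1-yl)-4-methyl-7-[2-(triethylsilyloxy)propan-2-yl]cyclohept-2-en-1-one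
Conditions: C5H5NH[CrO3Cl] (pyridinium chlorochromate), 4 Å MS, CH2Cl2, rt
Reagents that add atoms: pyridinium chlorochromate, [O-][Cr](=O)(=O)Cl.c1cc[nH+]cc1
Why: Dauben–Babler oxidative transposition, in which the tertiary allylic chromate ester undergoes a [3,3] shift and the rearranged secondary chromate is oxidised, moves the oxygen from C1 to C6 and the double bond to C1=C5.

Step 9
Reactants: 10 (4R,7S)-3-(but-3-en-1-yl)-4-methyl-7-[2-(triethylsilyloxy)propan-2-yl]cyclohept-2-en-1-one
Product: 11 (4R,7S)-4-methyl-3-(3-oxobutyl)-7-[2-(triethylsilyloxy)propan-2-yl]cyclohept-2-en-1-one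
Conditions: PdCl2 (10 mol%), CuCl, O2 (1 atm), DMF/H2O 7:1, rt
Reagents that add atoms: water, O
Why: Tsuji–Wacker oxidation is selective for the monosubstituted terminal alkene and gives the methyl ketone (C4 with C15) by Markovnikov attack of water, leaving the trisubstituted enone alkene alone.

Step 10
Reactants: 11 (4R,7S)-4-methyl-3-(3-oxobutyl)-7-[2-(triethylsilyloxy)propan-2-yl]cyclohept-2-en-1-one
Product: 12 (1R,4R,5S,7S,10R)-4-hydroxy-11-(triethylsilyloxy)guaian-6-one
Conditions: [(Ph3P)CuH]6, toluene, −40 °C → rt; aq. NH4Cl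
Reagents that add atoms: none
Why: Copper hydride reductive aldol cyclisation, in which hydride adds to C1 from the face opposite the neighbouring C10 methyl (held pseudoaxial by allylic strain with the C1 side chain) and so sets H-1 trans to that methyl, while the copper enolate at C5 closes ring A on the side-chain ketone under neutral conditions that spare the epimerisable C7 centre (the C4 and C5 centres are transient).

Step 11
Reactants: 12 (1R,4R,5S,7S,10R)-4-hydroxy-11-(triethylsilyloxy)guaian-6-one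
Product: 14 (1R,7S,10R)-11-(triethylsilyloxy)guai-4-en-6-one, via tertiary mesylate 13 (not isolated)
Conditions: MeSO2Cl, Et3N, DMAP (cat.), CH2Cl2, 0 → 40 °C
Reagents that add atoms: none
Why: Mesylation of the tertiary aldol hydroxyl through sulfene and E1cB elimination by way of the C5 enolate should give the conjugated C4=C5 enone without acid, the silyl ether on C11 being a poor leaving group.

Step 12
Reactants: 14 (1R,7S,10R)-11-(triethylsilyloxy)guai-4-en-6-one
Product: 15 (1R,6R,7R,10R)-11-(triethylsilyloxy)guai-4-en-6-ol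
Conditions: LiBH(s-Bu)3, THF, −78 °C; aq. NH4Cl
Reagents that add atoms: none
Why: 1,2-Reduction of the fully β-substituted enone by the bulky hydride from the ring face opposite the C7 substituent should give the allylic alcohol with the C6 hydroxyl cis to that substituent, the configuration needed for the coming sigmatropic transfer.

Step 13
Reactants: 15 (1R,6R,7R,10R)-11-(triethylsilyloxy)guai-4-en-6-ol; 16 4-methylpentanoic acid
Product: 17 (1R,6R,7R,10R)-11-(triethylsilyloxy)guai-4-en-6-yl 4-methylpentanoate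
Conditions: EDC·HCl, DMAP, CH2Cl2, 0 °C → rt
Reagents that add atoms: none
Why: Steglich esterification under neutral carbodiimide conditions acylates the hindered allylic alcohol without ionising it.

Step 14
Reactants: 17 (1R,6R,7R,10R)-11-(triethylsilyloxy)guai-4-en-6-yl 4-methylpentanoate
Product: 20 (2R)-4-methyl-2-[(1R,4R,7R,10R)-11-(triethylsilyloxy)guai-5-en-4-yl]pentanoic acid, via (Z)-silyl ketene acetal 18 (not isolated), via trimethylsilyl ester 19 (not isolated)
Conditions: LiN(i-Pr)2, THF/DMPU 4:1, −78 °C; Me3SiCl, Et3N; −78 → 60 °C; aq. NaOH, then citric acid to pH 4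
Reagents that add atoms: none
Why: Ireland–Claisen rearrangement through a chair transition state, in which the C6–O bond breaks and the C4–C1' bond forms on the same face of the C4=C5–C6 allyl unit so that the C6 configuration is transferred to quaternary C4, while the (Z)-silyl ketene acetal formed by enolisation in THF/DMPU keeps the isobutyl group away from ring A and thereby sets C1', and the double bond moves to C5=C6.

Step 15
Reactants: 20 (2R)-4-methyl-2-[(1R,4R,7R,10R)-11-(triethylsilyloxy)guai-5-en-4-yl]pentanoic acid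
Product: 21 methyl (2R)-4-methyl-2-[(1R,4R,7R,10R)-11-(triethylsilyloxy)guai-5-en-4-yl]pentanoate
Conditions: Me3SiCHN2, MeOH/toluene, 0 °C → rt
Reagents that add atoms: (trimethylsilyl)diazomethane, C[Si](C)(C)C=[N+]=[N-]
Why: O-Methylation of the carboxylic acid with (trimethylsilyl)diazomethane in methanol is a neutral, chemoselective esterification and provides the alkyl ester that the ynolate chemistry requires.

Step 16
Reactants: 21 methyl (2R)-4-methyl-2-[(1R,4R,7R,10R)-11-(triethylsilyloxy)guai-5-en-4-yl]pentanoate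
Product: 24 (1R,4R,7R,10R)-4-[(3R)-5-methyl-1-(triisopropylsilyloxy)hex-1-yn-3-yl]-11-(triethylsilyloxy)guai-5-ene, via dibromo enolate 22 (not isolated), via lithium ynolate 23 (not isolated)
Conditions: CH2Br2, LiNC9H18 (lithium 2,2,6,6-tetramethylpiperidide), THF, −78 °C; add 21; n-BuLi, −78 → 20 °C; i-Pr3SiCl, −78 → 0 °C
Reagents that add atoms: dibromomethane, BrCBr; chlorotriisopropylsilane, CC(C)[Si](Cl)(C(C)C)C(C)C
Why: Kowalski ynolate formation, in which dibromomethyllithium adds to the ester, the dibromo ketone enolate undergoes bromine–lithium exchange and 1,2-shift of C1' with retention to the lithium ynolate, and the bulky silyl chloride silylates it on oxygen to the siloxyalkyne.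

Step 17
Reactants: 25 ethoxyacetylene
Product: 26 3-ethoxycyclobut-2-en-1-one
Conditions: CH2=C=O (gas, from acetone pyrolysis), CH2Cl2, −40 → 0 °C
Reagents that add atoms: ketene, C=C=O
Why: Thermal (2+2) cycloaddition of ketene with the ynol ether, the ether-bearing carbon bonding to the ketene CH2 carbon, gives the vinylogous ester cyclobutenone.

Step 18
Reactants: 24 (1R,4R,7R,10R)-4-[(3R)-5-methyl-1-(triisopropylsilyloxy)hex-1-yn-3-yl]-11-(triethylsilyloxy)guai-5-ene; 26 3-ethoxycyclobut-2-en-1-one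
Product: 31 5-ethoxy-2-[(1R)-3-methyl-1-[(1R,4R,7R,10R)-11-(triethylsilyloxy)guai-5-en-4-yl]butyl]-3-(triisopropylsilyloxy)phenol, via ethoxyvinylketene 27 (not isolated), via vinylcyclobutenone 28 (not isolated), via dienylketene 29 (not isolated), via cyclohexadienone 30 (not isolated)
Conditions: toluene, 80 → 110 °C, argon, 26 (1.5 equiv) added in portions
Reagents that add atoms: none
Why: On heating, 26 undergoes four-electron electrocyclic opening to ethoxyvinylketene 27; the electron-rich alkyne carbon of 24 that carries C1' attacks the ketene carbonyl carbon and the (2+2) adduct 28 forms, which opens again to dienylketene 29 and closes to dienone 30 before tautomerising to the phenol. The closest known reaction type is the Danheiser benzannulation of cyclobutenones with siloxy- and alkoxyalkynes, which gives resorcinol derivatives with this substitution pattern. The one ring formed, the benzene ring, closes by thermal six-electron (disrotatory) electrocyclisation of 29, joining the ketene carbon that becomes C–OH to the former CH2 of the cyclobutenone. No stereocentre is created, and C1' keeps its configuration because the alkyne is a linear spectator at that carbon and the medium is neutral. The step needs a single orientation of alkyne on ketene, and the polarisation of the siloxyalkyne (only the carbon remote from oxygen is nucleophilic) secures it, placing the ipso carbon between C–OH and C–OSi, the ethoxy group para, and the two CH positions where the formyl groups must go. The absence of acid, base or metal should leave C5=C6 and the tertiary silyl ether untouched.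

Step 19
Reactants: 31 5-ethoxy-2-[(1R)-3-methyl-1-[(1R,4R,7R,10R)-11-(triethylsilyloxy)guai-5-en-4-yl]butyl]-3-(triisopropylsilyloxy)phenol
Product: 32 5-ethoxy-2-[(1R)-3-methyl-1-[(1R,4R,7R,10R)-11-(triethylsilyloxy)guai-5-en-4-yl]butyl]benzene-1,3-diol
Conditions: Bu4NF (1.1 equiv), THF, 0 °C; aq. NH4Cl
Reagents that add atoms: none
Why: Fluoride cleaves the aryl silyl ether much faster than the hindered tertiary alkyl silyl ether because phenoxide is the better leaving group, so one equivalent at low temperature should free the second phenol only.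

Step 20
Reactants: 32 5-ethoxy-2-[(1R)-3-methyl-1-[(1R,4R,7R,10R)-11-(triethylsilyloxy)guai-5-en-4-yl]butyl]benzene-1,3-diol
Product: 34 2-ethoxy-4,6-dihydroxy-5-[(1R)-3-methyl-1-[(1R,4R,7R,10R)-11-(triethylsilyloxy)guai-5-en-4-yl]butyl]benzene-1,3-dicarbaldehyde, via bis(iminium) salt 33 (not isolated)
Conditions: POCl3, DMF, MeCN, 0 °C → rt; then aq. NaOAc, rt
Reagents that add atoms: N,N-dimethylformamide, CN(C)C=O; water, O
Why: Vilsmeier–Haack formylation of the doubly activated resorcinol monoether attacks the only two free ring positions, each ortho or para to every oxygen, and aqueous acetate hydrolyses the iminium groups to the aldehydes in a DMF-buffered medium that should spare C5=C6 and the silyl ether.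

Step 21
Reactants: 34 2-ethoxy-4,6-dihydroxy-5-[(1R)-3-methyl-1-[(1R,4R,7R,10R)-11-(triethylsilyloxy)guai-5-en-4-yl]butyl]benzene-1,3-dicarbaldehyde
Product: 35 2,4,6-trihydroxy-5-[(1R)-3-methyl-1-[(1R,4R,7R,10R)-11-(triethylsilyloxy)guai-5-en-4-yl]butyl]benzene-1,3-dicarbaldehyde
Conditions: n-PrSLi (excess), DMPU, 100 °C; aq. NH4Cl
Reagents that add atoms: none
Why: SN2 dealkylation by a soft thiolate is chosen because the ethyl ether lies between two formyl groups and releases a strongly stabilised phenoxide, so it can be cleaved under basic conditions that cannot protonate C5=C6 or ionise C11.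

Step 22
Reactants: 35 2,4,6-trihydroxy-5-[(1R)-3-methyl-1-[(1R,4R,7R,10R)-11-(triethylsilyloxy)guai-5-en-4-yl]butyl]benzene-1,3-dicarbaldehyde
Product: 36 (−)-macrocarpal D, 2,4,6-trihydroxy-5-[(1R)-1-[(1R,4R,7R,10R)-11-hydroxyguai-5-en-4-yl]-3-methylbutyl]benzene-1,3-dicarbaldehyde
Conditions: HF·pyridine, pyridine, THF, 0 °C → rt
Reagents that add atoms: none
Why: Buffered fluoride cleaves the remaining tertiary triethylsilyl ether without acid strong enough to add a phenol across C5=C6.

Compound list (R = (1R)-3-methyl-1-[(1R,4R,7R,10R)-11-(triethylsilyloxy)guai-5-en-4-yl]butyl where used)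

1 | (R)-(−)-carvone | CC1=CC[C@H](CC1=O)C(C)=C | starting material
2 | (5R)-5-(2-hydroxypropan-2-yl)-2-methylcyclohex-2-en-1-one | CC1=CC[C@H](CC1=O)C(C)(C)O | intermediate
3 | (5R)-2-methyl-5-[2-(triethylsilyloxy)propan-2-yl]cyclohex-2-en-1-one | CC1=CC[C@H](CC1=O)C(C)(C)O[Si](CC)(CC)CC | intermediate
4 | (2R,5R)-2-methyl-5-[2-(triethylsilyloxy)propan-2-yl]cyclohexan-1-one (trans) | C[C@@H]1CC[C@H](CC1=O)C(C)(C)O[Si](CC)(CC)CC | intermediate
5 | (3R,6R)-6-methyl-3-[2-(triethylsilyloxy)propan-2-yl]-1-(trimethylsilyloxy)cyclohex-1-ene | C[C@@H]1CC[C@H](C=C1O[Si](C)(C)C)C(C)(C)O[Si](CC)(CC)CC | intermediate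
6 | 2-methyl-5-[2-(triethylsilyloxy)propan-2-yl]-1-(trimethylsilyloxy)bicyclo[4.1.0]heptane (C2, C5 as in 5; cyclopropane face isomers) | C[C@@H]1CC[C@H](C2CC12O[Si](C)(C)C)C(C)(C)O[Si](CC)(CC)CC | intermediate
7 | 3-chloro-7-methyl-4-[2-(triethylsilyloxy)propan-2-yl]cycloheptan-1-one (C4, C7 as in 8; chloride epimers; formed in situ) | C[C@@H]1CC[C@H](C(Cl)CC1=O)C(C)(C)O[Si](CC)(CC)CC | intermediate
8 | (4R,7R)-7-methyl-4-[2-(triethylsilyloxy)propan-2-yl]cyclohept-2-en-1-one | C[C@@H]1CC[C@H](C=CC1=O)C(C)(C)O[Si](CC)(CC)CC | intermediate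
9 | (4R,7R)-1-(but-3-en-1-yl)-7-methyl-4-[2-(triethylsilyloxy)propan-2-yl]cyclohept-2-en-1-ol (C1 epimers) | C[C@@H]1CC[C@H](C=CC1(O)CCC=C)C(C)(C)O[Si](CC)(CC)CC | intermediate
10 | (4R,7S)-3-(but-3-en-1-yl)-4-methyl-7-[2-(triethylsilyloxy)propan-2-yl]cyclohept-2-en-1-one | C[C@@H]1CC[C@@H](C(C)(C)O[Si](CC)(CC)CC)C(=O)C=C1CCC=C | intermediate
11 | (4R,7S)-4-methyl-3-(3-oxobutyl)-7-[2-(triethylsilyloxy)propan-2-yl]cyclohept-2-en-1-one | C[C@@H]1CC[C@@H](C(C)(C)O[Si](CC)(CC)CC)C(=O)C=C1CCC(C)=O | intermediate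
12 | (1R,4R,5S,7S,10R)-4-hydroxy-11-(triethylsilyloxy)guaian-6-one (cis-fused aldol) | C[C@@]1(O)CC[C@H]2[C@@H]1C(=O)[C@H](C(C)(C)O[Si](CC)(CC)CC)CC[C@H]2C | intermediate
13 | 4-O-methanesulfonate of 12 (formed in situ) | C[C@@]1(OS(C)(=O)=O)CC[C@H]2[C@@H]1C(=O)[C@H](C(C)(C)O[Si](CC)(CC)CC)CC[C@H]2C | intermediate
14 | (1R,7S,10R)-11-(triethylsilyloxy)guai-4-en-6-one | CC1=C2C(=O)[C@H](C(C)(C)O[Si](CC)(CC)CC)CC[C@@H](C)[C@H]2CC1 | intermediate
15 | (1R,6R,7R,10R)-11-(triethylsilyloxy)guai-4-en-6-ol (6-OH cis to the C7 side chain) | CC1=C2[C@H](O)[C@H](C(C)(C)O[Si](CC)(CC)CC)CC[C@@H](C)[C@H]2CC1 | intermediate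
16 | 4-methylpentanoic acid | CC(C)CCC(=O)O | starting material
17 | (1R,6R,7R,10R)-11-(triethylsilyloxy)guai-4-en-6-yl 4-methylpentanoate | CC1=C2[C@H](OC(=O)CCC(C)C)[C@H](C(C)(C)O[Si](CC)(CC)CC)CC[C@@H](C)[C@H]2CC1 | intermediate
18 | (Z)-trimethylsilyl ketene acetal of 17, isobutyl cis to OSiMe3 (formed in situ) | CC1=C2[C@H](O/C(O[Si](C)(C)C)=C/CC(C)C)[C@H](C(C)(C)O[Si](CC)(CC)CC)CC[C@@H](C)[C@H]2CC1 | intermediate
19 | trimethylsilyl ester of 20 (formed in situ) | CC(C)C[C@@H](C(=O)O[Si](C)(C)C)[C@@]1(C)CC[C@H]2C1=C[C@H](C(C)(C)O[Si](CC)(CC)CC)CC[C@H]2C | intermediate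
20 | (2R)-4-methyl-2-[(1R,4R,7R,10R)-11-(triethylsilyloxy)guai-5-en-4-yl]pentanoic acid | CC(C)C[C@@H](C(=O)O)[C@@]1(C)CC[C@H]2C1=C[C@H](C(C)(C)O[Si](CC)(CC)CC)CC[C@H]2C | intermediate
21 | methyl (2R)-4-methyl-2-[(1R,4R,7R,10R)-11-(triethylsilyloxy)guai-5-en-4-yl]pentanoate | CC(C)C[C@@H](C(=O)OC)[C@@]1(C)CC[C@H]2C1=C[C@H](C(C)(C)O[Si](CC)(CC)CC)CC[C@H]2C | intermediate
22 | lithium enolate of the dibromomethyl ketone from 21 (formed in situ) | CC(C)C[C@@H](C(O[Li])=C(Br)Br)[C@@]1(C)CC[C@H]2C1=C[C@H](C(C)(C)O[Si](CC)(CC)CC)CC[C@H]2C | intermediate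
23 | lithium ynolate, C1'–C≡C–OLi (formed in situ) | CC(C)C[C@@H](C#CO[Li])[C@@]1(C)CC[C@H]2C1=C[C@H](C(C)(C)O[Si](CC)(CC)CC)CC[C@H]2C | intermediate
24 | (1R,4R,7R,10R)-4-[(3R)-5-methyl-1-(triisopropylsilyloxy)hex-1-yn-3-yl]-11-(triethylsilyloxy)guai-5-ene (key-step precursor) | CC(C)C[C@@H](C#CO[Si](C(C)C)(C(C)C)C(C)C)[C@@]1(C)CC[C@H]2C1=C[C@H](C(C)(C)O[Si](CC)(CC)CC)CC[C@H]2C | intermediate
25 | ethoxyacetylene | C#COCC | starting material
26 | 3-ethoxycyclobut-2-en-1-one | CCOC1=CC(=O)C1 | intermediate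
27 | 3-ethoxybuta-1,3-dien-1-one, the ethoxyvinylketene (formed in situ) | C=C(OCC)C=C=O | intermediate
28 | 4-(1-ethoxyethenyl)-2-R-3-(triisopropylsilyloxy)cyclobut-2-en-1-one (ring C4 epimers; formed in situ) | CC(C)C[C@@H](C3=C(O[Si](C(C)C)(C(C)C)C(C)C)C(C(OCC)=C)C3=O)[C@@]1(C)CC[C@H]2C1=C[C@H](C(C)(C)O[Si](CC)(CC)CC)CC[C@H]2C | intermediate
29 | 5-ethoxy-2-R-3-(triisopropylsilyloxy)hexa-1,3,5-trien-1-one, ketene and ethoxyvinyl groups cis (formed in situ) | CC(C)C[C@@H](C(=C=O)/C(O[Si](C(C)C)(C(C)C)C(C)C)=C\C(OCC)=C)[C@@]1(C)CC[C@H]2C1=C[C@H](C(C)(C)O[Si](CC)(CC)CC)CC[C@H]2C | intermediate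
30 | 5-ethoxy-2-R-3-(triisopropylsilyloxy)cyclohexa-2,4-dien-1-one (formed in situ) | CC(C)C[C@@H](C3=C(O[Si](C(C)C)(C(C)C)C(C)C)C=C(OCC)CC3=O)[C@@]1(C)CC[C@H]2C1=C[C@H](C(C)(C)O[Si](CC)(CC)CC)CC[C@H]2C | intermediate
31 | 5-ethoxy-2-R-3-(triisopropylsilyloxy)phenol (key-step product) | CC(C)C[C@@H](c1c(O)cc(OCC)cc1O[Si](C(C)C)(C(C)C)C(C)C)[C@@]1(C)CC[C@H]2C1=C[C@H](C(C)(C)O[Si](CC)(CC)CC)CC[C@H]2C | intermediate
32 | 5-ethoxy-2-R-benzene-1,3-diol | CC(C)C[C@@H](c1c(O)cc(OCC)cc1O)[C@@]1(C)CC[C@H]2C1=C[C@H](C(C)(C)O[Si](CC)(CC)CC)CC[C@H]2C | intermediate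
33 | bis(dimethyliminium) dichloride of 34 (formed in situ) | CC(C)C[C@@H](c1c(O)c(C=[N+](C)C)c(OCC)c(C=[N+](C)C)c1O)[C@@]1(C)CC[C@H]2C1=C[C@H](C(C)(C)O[Si](CC)(CC)CC)CC[C@H]2C.[Cl-].[Cl-] | intermediate
34 | 2-ethoxy-4,6-dihydroxy-5-R-benzene-1,3-dicarbaldehyde | CC(C)C[C@@H](c1c(O)c(C=O)c(OCC)c(C=O)c1O)[C@@]1(C)CC[C@H]2C1=C[C@H](C(C)(C)O[Si](CC)(CC)CC)CC[C@H]2C | intermediate
35 | 2,4,6-trihydroxy-5-R-benzene-1,3-dicarbaldehyde (11-O-triethylsilyl macrocarpal D) | CC(C)C[C@@H](c1c(O)c(C=O)c(O)c(C=O)c1O)[C@@]1(C)CC[C@H]2C1=C[C@H](C(C)(C)O[Si](CC)(CC)CC)CC[C@H]2C | intermediate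
36 | (−)-macrocarpal D, (1R,4R,7R,10R,1'R) | CC(C)C[C@@H](c1c(O)c(C=O)c(O)c(C=O)c1O)[C@@]1(C)CC[C@H]2C1=C[C@H](C(C)(C)O)CC[C@H]2C | target

Total step count: 22. Longest linear sequence: 21 steps (1 → 36 through steps 1–16 and 18–22; step 17 is a one-step side branch).

Steps most likely to fail

Step 18. The intermolecular (2+2) has to form a bond at an alkyne carbon attached to the neopentyl-type C1'. It may be outpaced by dimerisation of the ethoxyvinylketene, or by thermal rearrangement of the siloxyalkyne on prolonged heating. The fallback inverts the roles so that the crowded carbon is part of the ketene. It sets out from acid 20. Oxalyl chloride gives the acid chloride F1, and diazomethane converts it into the α-diazo ketone F2. Photochemical Wolff rearrangement of F2 in the presence of ethoxyacetylene 25 gives the monosubstituted ketene F3, which is trapped by (2+2) as the 4-substituted 3-ethoxycyclobutenone F4. Heating F4 with more 25 in toluene runs the same benzannulation with the hindered group on the cyclobutenone and gives the 3,5-diethoxyphenol F5. Vilsmeier diformylation gives the dialdehyde F6, and n-PrSLi removes both ethyl groups (each ortho to a formyl group), so the route is rejoined at 35.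

Step 16. Addition of dibromomethyllithium to the shielded ester carbonyl may stall, or deprotonation at C1' may compete and erode its configuration. The fallback makes the ynolate by oxidation of an acetylide and not by carbenoid rearrangement. It sets out from ester 21. Reduction with i-Bu2AlH at −78 °C gives the aldehyde F7, and Ohira–Bestmann homologation (dimethyl 1-diazo-2-oxopropylphosphonate, K2CO3, MeOH) gives the terminal alkyne F8. Deprotonation with n-BuLi, oxidation of the acetylide with LiOOt-Bu and O-silylation with i-Pr3SiOTf give ynolate 23 and then siloxyalkyne 24, where the route is rejoined.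

Step 21. SN2 attack on an ethyl group is slow, so forcing conditions may degrade the phenolic dialdehyde before dealkylation is complete. The fallback removes the alkyl ether from the design. It sets out from cyclobutenone 26 and alkyne 24. Cold dilute HCl hydrolyses 26 to cyclobutane-1,3-dione F9, and i-Pr3SiOTf/Et3N gives 3-(triisopropylsilyloxy)cyclobut-2-en-1-one F10. F10 and 24 under the conditions of step 18 give the bis(silyl) ether F11. Bu4NF frees both phenols to the alkylphloroglucinol F12, and Vilsmeier diformylation as in step 20 gives 35 directly, where the route is rejoined.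

Further compounds

F1 | step 18 | (2R)-4-methyl-2-[(1R,4R,7R,10R)-11-(triethylsilyloxy)guai-5-en-4-yl]pentanoyl chloride | CC(C)C[C@@H](C(=O)Cl)[C@@]1(C)CC[C@H]2C1=C[C@H](C(C)(C)O[Si](CC)(CC)CC)CC[C@H]2C
F2 | step 18 | α-diazo ketone from F1 | CC(C)C[C@@H](C(=O)C=[N+]=[N-])[C@@]1(C)CC[C@H]2C1=C[C@H](C(C)(C)O[Si](CC)(CC)CC)CC[C@H]2C
F3 | step 18 | ketene C1'–CH=C=O | CC(C)C[C@@H](C=C=O)[C@@]1(C)CC[C@H]2C1=C[C@H](C(C)(C)O[Si](CC)(CC)CC)CC[C@H]2C
F4 | step 18 | 3-ethoxy-4-[(1S)-3-methyl-1-[(1R,4R,7R,10R)-11-(triethylsilyloxy)guai-5-en-4-yl]butyl]cyclobut-2-en-1-one (ring C4 epimers) | CC(C)C[C@@H](C3C(=O)C=C3OCC)[C@@]1(C)CC[C@H]2C1=C[C@H](C(C)(C)O[Si](CC)(CC)CC)CC[C@H]2C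
F5 | step 18 | 3,5-diethoxy-2-R-phenol | CC(C)C[C@@H](c3c(O)cc(OCC)cc3OCC)[C@@]1(C)CC[C@H]2C1=C[C@H](C(C)(C)O[Si](CC)(CC)CC)CC[C@H]2C
F6 | step 18 | 2,4-diethoxy-6-hydroxy-5-R-benzene-1,3-dicarbaldehyde | CC(C)C[C@@H](c3c(O)c(C=O)c(OCC)c(C=O)c3OCC)[C@@]1(C)CC[C@H]2C1=C[C@H](C(C)(C)O[Si](CC)(CC)CC)CC[C@H]2C
F7 | step 16 | (2R)-4-methyl-2-[(1R,4R,7R,10R)-11-(triethylsilyloxy)guai-5-en-4-yl]pentanal | CC(C)C[C@@H](C=O)[C@@]1(C)CC[C@H]2C1=C[C@H](C(C)(C)O[Si](CC)(CC)CC)CC[C@H]2C
F8 | step 16 | (1R,4R,7R,10R)-4-[(3S)-5-methylhex-1-yn-3-yl]-11-(triethylsilyloxy)guai-5-ene | CC(C)C[C@@H](C#C)[C@@]1(C)CC[C@H]2C1=C[C@H](C(C)(C)O[Si](CC)(CC)CC)CC[C@H]2C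
F9 | step 21 | cyclobutane-1,3-dione | O=C1CC(=O)C1
F10 | step 21 | 3-(triisopropylsilyloxy)cyclobut-2-en-1-one | O=C1C=C(O[Si](C(C)C)(C(C)C)C(C)C)C1
F11 | step 21 | 2-R-3,5-bis(triisopropylsilyloxy)phenol | CC(C)C[C@@H](c3c(O)cc(O[Si](C(C)C)(C(C)C)C(C)C)cc3O[Si](C(C)C)(C(C)C)C(C)C)[C@@]1(C)CC[C@H]2C1=C[C@H](C(C)(C)O[Si](CC)(CC)CC)CC[C@H]2C
F12 | step 21 | 2-R-benzene-1,3,5-triol | CC(C)C[C@@H](c3c(O)cc(O)cc3O)[C@@]1(C)CC[C@H]2C1=C[C@H](C(C)(C)O[Si](CC)(CC)CC)CC[C@H]2C
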